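With the benzene ring numbered C1 (CO2H), C2 and C4 (OH), C3 (H), C5 (CH3) and C6 (13-methyltetradecyl), everything rests on cutting the two neighbouring bonds C6–C1′ and C5–CH3 together. C6 lies meta to both oxygens, so no electrophilic substitution can reach it. The route instead exploits the C5–C6 edge of the ring, flanked by the C4 oxygen, as the triple bond of 3,5-dimethoxybenzyne. In one operation, commercial 1-chloro-3,5-dimethoxybenzene is dehydrochlorinated, 13-methyltetradecylmagnesium bromide adds at C6, and the arylmagnesium formed at C5 is methylated with iodomethane. The precursor is thus an unadorned chloroarene with both oxygens already in place; C1 is carboxylated afterwards.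

Key step: step 4

Remark: ring positions are cited with the numbering of the target in every compound (C1′ is the first chain carbon); the target has no stereocentre.

Step 1
Reactants: 1 11-bromoundecan-1-ol; 2 isobutylmagnesium bromide
Product: 3 13-methyltetradecan-1-ol
Conditions: 2 (2.5 equiv), Li2CuCl4 (cat.), THF, −10 °C to rt
Reagents that add atoms: none
Why: Copper-catalysed cross-coupling of a primary alkyl bromide with a primary Grignard reagent (Li2CuCl4 catalysis) should join the two sp3 carbons cleanly, the hydroxyl group being masked in the flask as its magnesium alkoxide by the first equivalent of 2.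

Step 2
Reactants: 3 13-methyltetradecan-1-ol
Product: 4 1-bromo-13-methyltetradecane
Conditions: CBr4, PPh3, CH2Cl2, 0 °C to rt
Reagents that add atoms: carbon tetrabromide, BrC(Br)(Br)Br
Why: Appel reaction: the alkoxyphosphonium ion formed from the unhindered primary alcohol should be displaced by bromide in a clean SN2 step, with the remote isopropyl terminus untouched.

Step 3
Reactants: 4 1-bromo-13-methyltetradecane
Product: 5 13-methyltetradecylmagnesium bromide
Conditions: Mg turnings, I2 (cat.), THF, 40–60 °C; solution used directly
Reagents that add atoms: magnesium, [Mg]
Why: Oxidative insertion of magnesium into a primary C–Br bond (Grignard formation) is reliable for long-chain bromides, and slow addition of 4 to excess activated metal should keep Wurtz coupling low.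

Step 4
Reactants: 6 1-chloro-3,5-dimethoxybenzene; 5 13-methyltetradecylmagnesium bromide; 7 iodomethane
Product: 11 1,5-dimethoxy-2-methyl-3-(13-methyltetradecyl)benzene, via (2-chloro-4,6-dimethoxyphenyl)lithium 8 (not isolated), via 3,5-dimethoxybenzyne 9 (not isolated), via arylmagnesium bromide 10 (not isolated)
Conditions: lithium 2,2,6,6-tetramethylpiperidide (LiTMP), THF, −78 °C; then 5 (2 equiv), −78 °C to rt, then 40 °C; then 7 (excess), Li2CuCl4 (cat.), 0 °C to rt
Reagents that add atoms: none
Why: LiTMP removes the ring hydrogen lying between chlorine and a methoxy group of 6 to give 8 (metalation between the two methoxy groups is a reversible dead end that the liberated amine returns to 6), and on warming 8 expels LiCl to form aryne 9, whose triple bond corresponds to the C5–C6 edge of the target. The C–Mg bond of 5 then adds across the strained in-plane π bond to give arylmagnesium 10 (new bond C6–C1′), and 10 is methylated by iodomethane, with Li2CuCl4 added to speed substitution at the crowded aryl–metal centre (new bond C5–CH3). The closest known reaction type is the addition of alkyllithium and Grignard reagents to 3-alkoxybenzynes generated by base-induced dehydrohalogenation, followed by electrophilic quench of the ortho-alkoxy arylmetal. No ring is closed and no stereocentre is created. The selectivity required is attack at the aryne carbon remote from oxygen, and the methoxy group beside the triple bond secures it: its inductive pull and the resulting angle distortion make the distal carbon the electrophilic terminus and place the developing carbanion next to oxygen, which also chelates the metal until the electrophile arrives.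

Step 5
Reactants: 11 1,5-dimethoxy-2-methyl-3-(13-methyltetradecyl)benzene
Product: 12 2-bromo-1,5-dimethoxy-4-methyl-3-(13-methyltetradecyl)benzene
Conditions: NBS (1.05 equiv), MeCN/CH2Cl2, 0 °C to rt, dark
Reagents that add atoms: N-bromosuccinimide, O=C1CCC(=O)N1Br
Why: Electrophilic aromatic bromination with NBS in a polar medium should occur at C1, which is para to the C4 methoxy group and ortho to the C2 methoxy group, whereas C3 is shielded on both sides by O-methyl groups, the C4 one being turned toward C3 by the C5 methyl group.

Step 6
Reactants: 12 2-bromo-1,5-dimethoxy-4-methyl-3-(13-methyltetradecyl)benzene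
Product: 14 4,6-dimethoxy-3-methyl-2-(13-methyltetradecyl)benzoic acid, via aryllithium 13 (not isolated)
Conditions: n-butyllithium (n-BuLi), THF, −78 °C; CO2 (g), −78 °C to rt; then aq. HCl
Reagents that add atoms: carbon dioxide, O=C=O
Why: Bromine–lithium exchange is faster than any deprotonation at −78 °C and gives aryllithium 13, held by the neighbouring methoxy oxygen, which should add to carbon dioxide to give the carboxylate (carboxylation of an organolithium), released as the acid on acidification.

Step 7
Reactants: 14 4,6-dimethoxy-3-methyl-2-(13-methyltetradecyl)benzoic acid
Product: 15 4,6-dihydroxy-3-methyl-2-(13-methyltetradecyl)benzoic acid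
Conditions: BBr3 (5 equiv), CH2Cl2, −78 °C to rt; then ice-water
Reagents that add atoms: none
Why: Lewis-acid ether cleavage: BBr3 coordinates each methoxy oxygen and bromide removes the methyl group by SN2, the C2 ether being assisted by chelation to the carboxyl group, while the mild temperature and cold quench should spare the resorcylic acid from protodecarboxylation.

Compound list
1 | 11-bromoundecan-1-ol | OCCCCCCCCCCCBr | starting material
2 | isobutylmagnesium bromide | CC(C)C[Mg]Br | starting material
3 | 13-methyltetradecan-1-ol | OCCCCCCCCCCCCC(C)C | intermediate
4 | 1-bromo-13-methyltetradecane | BrCCCCCCCCCCCCC(C)C | intermediate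
5 | 13-methyltetradecylmagnesium bromide | CC(C)CCCCCCCCCCCC[Mg]Br | intermediate
6 | 1-chloro-3,5-dimethoxybenzene | COc1cc(Cl)cc(OC)c1 | starting material
7 | iodomethane | CI | starting material
8 | (2-chloro-4,6-dimethoxyphenyl)lithium | [Li]c1c(Cl)cc(OC)cc1OC | intermediate
9 | 3,5-dimethoxybenzyne (1,2-didehydro-3,5-dimethoxybenzene) | COC1=CC(OC)=CC#C1 | intermediate
10 | [2,4-dimethoxy-6-(13-methyltetradecyl)phenyl]magnesium bromide | COc1cc(OC)c([Mg]Br)c(CCCCCCCCCCCCC(C)C)c1 | intermediate
11 | 1,5-dimethoxy-2-methyl-3-(13-methyltetradecyl)benzene | COc1cc(OC)c(C)c(CCCCCCCCCCCCC(C)C)c1 | intermediate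
12 | 2-bromo-1,5-dimethoxy-4-methyl-3-(13-methyltetradecyl)benzene | COc1cc(OC)c(C)c(CCCCCCCCCCCCC(C)C)c1Br | intermediate
13 | [4,6-dimethoxy-3-methyl-2-(13-methyltetradecyl)phenyl]lithium | [Li]c1c(OC)cc(OC)c(C)c1CCCCCCCCCCCCC(C)C | intermediate
14 | 4,6-dimethoxy-3-methyl-2-(13-methyltetradecyl)benzoic acid | COc1cc(OC)c(C(=O)O)c(CCCCCCCCCCCCC(C)C)c1C | intermediate
15 | 4,6-dihydroxy-3-methyl-2-(13-methyltetradecyl)benzoic acid | Cc1c(O)cc(O)c(C(=O)O)c1CCCCCCCCCCCCC(C)C | target

Total step count: 7 steps.
Longest linear sequence: 7 steps (1 → 3 → 4 → 5 → 11 → 12 → 14 → 15).

Steps most likely to fail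

Step 4. The sequence may break down at three points. Metalation can rest at the position between the two methoxy groups or, after lithium–magnesium exchange, at an ortho-chloro arylmagnesium that eliminates only sluggishly. The amide base can add to the aryne in competition with the Grignard reagent. The crowded arylmagnesium can be protonated before it is methylated. The fallback separates chain attachment from methylation and sets out from 6 and 5. A Kumada coupling catalysed by the divalent nickel complex NiCl2(dppp) in THF should give 1,3-dimethoxy-5-(13-methyltetradecyl)benzene F1. NBS in acetonitrile should then brominate ortho to the chain and para to a methoxy group to give 2-bromo-1,5-dimethoxy-3-(13-methyltetradecyl)benzene F2. Bromine–lithium exchange with n-BuLi at −78 °C should give [2,4-dimethoxy-6-(13-methyltetradecyl)phenyl]lithium F3, which is alkylated by iodomethane 7. The fallback comes back to the route at 11.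

Step 7. Acid-promoted loss of carbon dioxide from the electron-rich resorcylic acid, or incomplete cleavage of the C4 ether, may erode the last step. The fallback sets out from 11 and removes the methyl ethers before any carboxyl group is present. BBr3 in CH2Cl2 should give 4-methyl-5-(13-methyltetradecyl)benzene-1,3-diol F4. Heating F4 with methylmagnesium carbonate (MeOMgOCO2Me) in DMF, followed by cold acidification, is a Kolbe–Schmitt-type ortho-carboxylation run under basic, chelating conditions. It is reversible and is expected to settle at C1, para to the C4 oxygen, as in the conversion of 5-alkylresorcinols into 6-alkyl-2,4-dihydroxybenzoic acids. The fallback replaces steps 5 to 7 and comes back to the route at 15.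

Step 5. Substitution may stray to C3, continue to a dibromide, or switch to radical bromination of a benzylic position. The fallback sets out from 11 and introduces the carboxyl carbon directly. Vilsmeier–Haack formylation (POCl3, DMF, then aqueous hydrolysis) uses a bulky, weakly electrophilic chloroiminium ion that should be more selective for the para position C1, and the formyl group deactivates the ring after one substitution. This should give 4,6-dimethoxy-3-methyl-2-(13-methyltetradecyl)benzaldehyde F5. Pinnick oxidation (NaClO2, NaH2PO4, 2-methyl-2-butene, t-BuOH/H2O) should then convert F5 into the acid. The fallback replaces steps 5 and 6 and comes back to the route at 14.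

Further compounds
F1 | step 4 | 1,3-dimethoxy-5-(13-methyltetradecyl)benzene | COc1cc(OC)cc(CCCCCCCCCCCCC(C)C)c1
F2 | step 4 | 2-bromo-1,5-dimethoxy-3-(13-methyltetradecyl)benzene | COc1cc(OC)c(Br)c(CCCCCCCCCCCCC(C)C)c1
F3 | step 4 | [2,4-dimethoxy-6-(13-methyltetradecyl)phenyl]lithium | [Li]c1c(OC)cc(OC)cc1CCCCCCCCCCCCC(C)C
F4 | step 7 | 4-methyl-5-(13-methyltetradecyl)benzene-1,3-diol | Cc1c(O)cc(O)cc1CCCCCCCCCCCCC(C)C
F5 | step 5 | 4,6-dimethoxy-3-methyl-2-(13-methyltetradecyl)benzaldehyde | COc1cc(OC)c(C=O)c(CCCCCCCCCCCCC(C)C)c1C
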